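**Retrosynthetic overview**

1. The target is epicatechin 3-O-gallate-(4β→8)-epicatechin 3-O-gallate-(4β→6)-catechin. The last disconnections are global hydrogenolysis (nineteen benzyl ethers, two C–Br bonds) and the upper C4–C8 interflavan bond, made by Friedel–Crafts union with a bromo-capped 4β-(2-ethoxyethoxy)epicatechin gallate derived from (−)-epicatechin.
2. Key disconnection: ring C of the middle unit is opened at C2–C3 together with the C4–C6 interflavan bond. This leaves three simple pieces: a (Z)-2-(2-hydroxyaryl)ethenyl gallate, 3,4-bis(benzyloxy)benzaldehyde, and 8-bromo-penta-O-benzylcatechin from (+)-catechin.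
3. Enabling feature of the middle unit: O1 and ring B flank C2, so C2 can be an oxocarbenium carbon. The oxygens at C5 and C7 of ring A lie ortho and para to C4a, so the C3=C4 styrene is nucleophilic at C3 and the cation appears at C4. There the carbonyl oxygen of the galloyl ester on O3 can bridge it.
4. Ring order: the benzopyran rings of the upper and lower units come from the chiral pool, and ring A of the middle unit from 2,4,6-trihydroxybenzaldehyde. Ring C of the middle unit is the only ring constructed, in step 9; a transient dioxolanylium ring on C3–C4 forms and opens in the same flask.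

Key step: step 9

Assumption: the confined chiral imidodiphosphorimidate acid (IDPi) is a known catalyst class prepared separately and not counted in the steps; its sense of induction is to be established in the first runs.

**Route**

Step 1
Reactants: 1 (+)-catechin; 2 benzyl bromide
Product: 3 5,7,3',4'-tetra-O-benzyl-(+)-catechin
Conditions: BnBr (4.4 equiv), K2CO3, DMF, 0 °C → rt
Reagents that add atoms: benzyl bromide 2, BrCc1ccccc1
Why: Williamson etherification with K2CO3 should alkylate only the four phenols, leaving the secondary 3-OH and both stereocentres untouched.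

Step 2
Reactants: 3 5,7,3',4'-tetra-O-benzyl-(+)-catechin; 2 benzyl bromide
Product: 4 3,5,7,3',4'-penta-O-benzyl-(+)-catechin
Conditions: NaH, BnBr, DMF, 0 °C → rt
Reagents that add atoms: benzyl bromide 2, BrCc1ccccc1
Why: Williamson etherification of the sodium alkoxide masks O3 so that it cannot trap cations in step 9, without touching C2 or C3.

Step 3
Reactants: 4 3,5,7,3',4'-penta-O-benzyl-(+)-catechin; 5 N-bromosuccinimide
Product: 6 8-bromo-3,5,7,3',4'-penta-O-benzyl-(+)-catechin
Conditions: NBS, CH2Cl2, −78 °C → rt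
Reagents that add atoms: N-bromosuccinimide 5, O=C1CCC(=O)N1Br
Why: Electrophilic aromatic bromination of benzylated flavan-3-ols goes to C8 of ring A, which should leave C6 as the only nucleophilic carbon.

Step 4
Reactants: 7 2,4,6-trihydroxybenzaldehyde; 2 benzyl bromide
Product: 8 2,4-bis(benzyloxy)-6-hydroxybenzaldehyde
Conditions: BnBr (2.1 equiv), K2CO3, DMF, rt
Reagents that add atoms: benzyl bromide 2, BrCc1ccccc1
Why: In this Williamson etherification the hydroxyl hydrogen-bonded to the formyl group is the least nucleophilic and should stay free with two equivalents of halide.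

Step 5
Reactants: 8 2,4-bis(benzyloxy)-6-hydroxybenzaldehyde; 9 tert-butyldimethylsilyl chloride
Product: 10 2,4-bis(benzyloxy)-6-[(tert-butyldimethylsilyl)oxy]benzaldehyde
Conditions: TBSCl, imidazole, DMF, rt
Reagents that add atoms: tert-butyldimethylsilyl chloride 9, CC(C)(C)[Si](C)(C)Cl
Why: Imidazole-mediated silylation masks the phenol that becomes O1, so that it cannot add to the ruthenium vinylidene in step 7.

Step 6
Reactants: 10 2,4-bis(benzyloxy)-6-[(tert-butyldimethylsilyl)oxy]benzaldehyde; 11 (trimethylsilyl)diazomethane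
Product: 12 [3,5-bis(benzyloxy)-2-ethynylphenoxy](tert-butyl)dimethylsilane
Conditions: Me3SiCHN2, LiN(iPr)2, THF, −78 °C → rt
Reagents that add atoms: (trimethylsilyl)diazomethane 11, C[Si](C)(C)C=[N+]=[N-]
Why: Colvin homologation, in which the lithiated diazomethane adds to the aldehyde, Peterson elimination and loss of N2 give an alkylidene carbene, and its 1,2-hydrogen shift gives the terminal alkyne under conditions that spare the aryl silyl ether.

Step 7
Reactants: 12 [3,5-bis(benzyloxy)-2-ethynylphenoxy](tert-butyl)dimethylsilane; 13 3,4,5-tris(benzyloxy)benzoic acid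
Product: 14 (Z)-2-{2,4-bis(benzyloxy)-6-[(tert-butyldimethylsilyl)oxy]phenyl}ethenyl 3,4,5-tris(benzyloxy)benzoate
Conditions: Ru(η3-CH2CMeCH2)2(Ph2P(CH2)4PPh2) (5 mol %), toluene, 60 °C
Reagents that add atoms: 3,4,5-tris(benzyloxy)benzoic acid 13, OC(=O)c1cc(OCc2ccccc2)c(OCc2ccccc2)c(OCc2ccccc2)c1
Why: Ruthenium-vinylidene anti-Markovnikov hydro-oxycarbonylation of a terminal arylalkyne puts the carboxylate on the terminal carbon and should give the (Z)-enol ester, the alkene geometry that later places O3 axial.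

Step 8
Reactants: 14 (Z)-2-{2,4-bis(benzyloxy)-6-[(tert-butyldimethylsilyl)oxy]phenyl}ethenyl 3,4,5-tris(benzyloxy)benzoate
Product: 15 (Z)-2-[2,4-bis(benzyloxy)-6-hydroxyphenyl]ethenyl 3,4,5-tris(benzyloxy)benzoate
Conditions: HF·pyridine, pyridine, THF, 0 °C; used directly
Reagents that add atoms: none
Why: Buffered fluoride desilylation frees the phenol without forming a phenoxide that could take over the galloyl group, and should leave the enol ester geometry intact.

Step 9
Reactants: 15 (Z)-2-[2,4-bis(benzyloxy)-6-hydroxyphenyl]ethenyl 3,4,5-tris(benzyloxy)benzoate; 16 3,4-bis(benzyloxy)benzaldehyde; 6 8-bromo-3,5,7,3',4'-penta-O-benzyl-(+)-catechin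
Product: 19 5,7,3',4'-tetra-O-benzyl-3-O-(3,4,5-tri-O-benzylgalloyl)epicatechin-(4β→6)-8-bromo-3,5,7,3',4'-penta-O-benzylcatechin, via aryloxocarbenium ion 17 (not isolated), via dioxolanylium ion 18 (not isolated)
Conditions: 16 (1.0 equiv), 6 (1.5 equiv), IDPi (confined BINOL-derived N-triflyl imidodiphosphorimidate Brønsted acid, 5 mol %; enantiomer chosen for the configuration of 19), 5 Å MS, CHCl3, −40 → −20 °C
Reagents that add atoms: 3,4-bis(benzyloxy)benzaldehyde 16, O=Cc1ccc(OCc2ccccc2)c(OCc2ccccc2)c1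
Why: Proposed new method: an asymmetric oxa-Prins cyclisation of a 2-(2-acyloxyvinyl)phenol terminated by neighbouring-group capture and Friedel–Crafts arylation, reasoned as follows: the acid condenses phenol 15 with aldehyde 16 to the (E)-aryloxocarbenium ion 17 held as an ion pair with the confined chiral anion, the styrene carbon C3 adds to C2 and closes ring C (6-endo with respect to the C3=C4 bond), the C4 benzylic cation is bridged by the galloyl carbonyl oxygen to the five-membered 1,3-dioxolan-2-ylium ring of 18, and C6 of arene 6 opens this ring at C4 and releases the proton that turns the catalyst over. The closest known reaction types are the asymmetric Prins cyclisation of homoallylic alcohols with aldehydes under confined imidodiphosphorimidate acids, Prins/Friedel–Crafts cascades that give 4-aryltetrahydropyrans, and the Lewis-acid coupling of flavan-4-yl cations with flavan nucleophiles. The needed regioselectivity (bond from C2 to C3 and not to C4) is secured by the benzyloxy groups at C5 and C7 of ring A, which lie ortho and para to C4a, outweigh the weak enol-ester donor and stabilise the cation at C4. C2 and C3 are set together in a chair-like transition state in which ring B is equatorial on the (E)-oxocarbenium ion and the galloyloxy group is axial because the alkene is Z, which gives the 2,3-cis relation, while the chiral anion selects the oxocarbenium face and so the absolute (2R,3R) sense. C4 is set by the acyloxonium bridge, which occupies the face of O3 and forces the arene to enter trans to it (4β), with inversion at C4. The bromine at C8 of 6 leaves C6 as its only nucleophilic carbon (4→6 linkage), and the intramolecular ring closure is expected to outrun any direct attack of the protonated aldehyde on this hindered arene.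

Step 10
Reactants: 20 (−)-epicatechin; 2 benzyl bromide
Product: 21 5,7,3',4'-tetra-O-benzyl-(−)-epicatechin
Conditions: BnBr (4.4 equiv), K2CO3, DMF, 0 °C → rt
Reagents that add atoms: benzyl bromide 2, BrCc1ccccc1
Why: Williamson etherification of the four phenols only, as in step 1, with C2 and C3 untouched.

Step 11
Reactants: 21 5,7,3',4'-tetra-O-benzyl-(−)-epicatechin; 22 2-ethoxyethanol
Product: 23 5,7,3',4'-tetra-O-benzyl-4β-(2-ethoxyethoxy)epicatechin
Conditions: DDQ, 2-ethoxyethanol, CH2Cl2, rt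
Reagents that add atoms: 2-ethoxyethanol 22, CCOCCO
Why: DDQ benzylic oxidation abstracts hydride from C4 (activated by ring A), and the alcohol should add to the cation anti to the axial 3-OH to give the 4β ether.

Step 12
Reactants: 23 5,7,3',4'-tetra-O-benzyl-4β-(2-ethoxyethoxy)epicatechin; 5 N-bromosuccinimide
Product: 24 8-bromo-5,7,3',4'-tetra-O-benzyl-4β-(2-ethoxyethoxy)epicatechin
Conditions: NBS, CH2Cl2, −78 → 0 °C
Reagents that add atoms: N-bromosuccinimide 5, O=C1CCC(=O)N1Br
Why: Electrophilic aromatic bromination at C8 under neutral conditions caps the most nucleophilic carbon, so that the later electrophile cannot condense with itself.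

Step 13
Reactants: 24 8-bromo-5,7,3',4'-tetra-O-benzyl-4β-(2-ethoxyethoxy)epicatechin; 13 3,4,5-tris(benzyloxy)benzoic acid
Product: 25 8-bromo-5,7,3',4'-tetra-O-benzyl-4β-(2-ethoxyethoxy)epicatechin 3-O-(3,4,5-tri-O-benzylgallate)
Conditions: DCC, DMAP, CH2Cl2, rt
Reagents that add atoms: 3,4,5-tris(benzyloxy)benzoic acid 13, OC(=O)c1cc(OCc2ccccc2)c(OCc2ccccc2)c(OCc2ccccc2)c1
Why: Steglich esterification acylates the axial 3-OH without breaking its C–O bond, so C3 keeps its configuration.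

Step 14
Reactants: 19 5,7,3',4'-tetra-O-benzyl-3-O-(3,4,5-tri-O-benzylgalloyl)epicatechin-(4β→6)-8-bromo-3,5,7,3',4'-penta-O-benzylcatechin; 25 8-bromo-5,7,3',4'-tetra-O-benzyl-4β-(2-ethoxyethoxy)epicatechin 3-O-(3,4,5-tri-O-benzylgallate)
Product: 26 [8-bromo-5,7,3',4'-tetra-O-benzyl-3-O-(3,4,5-tri-O-benzylgalloyl)epicatechin]-(4β→8)-[5,7,3',4'-tetra-O-benzyl-3-O-(3,4,5-tri-O-benzylgalloyl)epicatechin]-(4β→6)-[8-bromo-3,5,7,3',4'-penta-O-benzylcatechin]
Conditions: Me3SiOSO2CF3 (cat.), CH2Cl2, −78 → −40 °C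
Reagents that add atoms: none
Why: Lewis-acid ionisation of the 4-(2-ethoxyethoxy) group gives the flavan-4-yl cation, and Friedel–Crafts attack by C8 of the middle unit of 19 (its most nucleophilic free carbon, C8 of the lower unit being brominated) trans to the participating 3-O-galloyl group should set the 4β configuration.

Step 15
Reactants: 26 the protected trimer
Product: 27 epicatechin 3-O-gallate-(4β→8)-epicatechin 3-O-gallate-(4β→6)-catechin (target)
Conditions: H2 (1 atm), Pd(OH)2/C, Et3N (2.2 equiv), THF/MeOH/H2O, rt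
Reagents that add atoms: none
Why: Palladium-catalysed hydrogenolysis should cleave all nineteen benzyl ethers and both aryl C–Br bonds while the esters, the interflavan bonds and all stereocentres are kept, with triethylamine taking up the HBr.

**Compound list**

1 | (+)-catechin | O[C@H]1Cc2c(O)cc(O)cc2O[C@@H]1c1ccc(O)c(O)c1 | starting material
2 | benzyl bromide | BrCc1ccccc1 | starting material
3 | 5,7,3',4'-tetra-O-benzyl-(+)-catechin | O[C@H]1Cc2c(OCc3ccccc3)cc(OCc3ccccc3)cc2O[C@@H]1c1ccc(OCc2ccccc2)c(OCc2ccccc2)c1 | intermediate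
4 | 3,5,7,3',4'-penta-O-benzyl-(+)-catechin | c1ccccc1CO[C@H]1Cc2c(OCc3ccccc3)cc(OCc3ccccc3)cc2O[C@@H]1c1ccc(OCc2ccccc2)c(OCc2ccccc2)c1 | intermediate
5 | N-bromosuccinimide | O=C1CCC(=O)N1Br | starting material
6 | 8-bromo-3,5,7,3',4'-penta-O-benzyl-(+)-catechin | c1ccccc1CO[C@H]1Cc2c(OCc3ccccc3)cc(OCc3ccccc3)c(Br)c2O[C@@H]1c1ccc(OCc2ccccc2)c(OCc2ccccc2)c1 | intermediate
7 | 2,4,6-trihydroxybenzaldehyde | O=Cc1c(O)cc(O)cc1O | starting material
8 | 2,4-bis(benzyloxy)-6-hydroxybenzaldehyde | O=Cc1c(O)cc(OCc2ccccc2)cc1OCc1ccccc1 | intermediate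
9 | tert-butyldimethylsilyl chloride | CC(C)(C)[Si](C)(C)Cl | starting material
10 | 2,4-bis(benzyloxy)-6-[(tert-butyldimethylsilyl)oxy]benzaldehyde | O=Cc1c(O[Si](C)(C)C(C)(C)C)cc(OCc2ccccc2)cc1OCc1ccccc1 | intermediate
11 | (trimethylsilyl)diazomethane | C[Si](C)(C)C=[N+]=[N-] | starting material
12 | [3,5-bis(benzyloxy)-2-ethynylphenoxy](tert-butyl)dimethylsilane | C#Cc1c(O[Si](C)(C)C(C)(C)C)cc(OCc2ccccc2)cc1OCc1ccccc1 | intermediate
13 | 3,4,5-tris(benzyloxy)benzoic acid | OC(=O)c1cc(OCc2ccccc2)c(OCc2ccccc2)c(OCc2ccccc2)c1 | starting material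
14 | (Z)-2-{2,4-bis(benzyloxy)-6-[(tert-butyldimethylsilyl)oxy]phenyl}ethenyl 3,4,5-tris(benzyloxy)benzoate | O=C(O/C=C\c1c(O[Si](C)(C)C(C)(C)C)cc(OCc2ccccc2)cc1OCc1ccccc1)c1cc(OCc2ccccc2)c(OCc2ccccc2)c(OCc2ccccc2)c1 | intermediate
15 | (Z)-2-[2,4-bis(benzyloxy)-6-hydroxyphenyl]ethenyl 3,4,5-tris(benzyloxy)benzoate | O=C(O/C=C\c1c(O)cc(OCc2ccccc2)cc1OCc1ccccc1)c1cc(OCc2ccccc2)c(OCc2ccccc2)c(OCc2ccccc2)c1 | intermediate
16 | 3,4-bis(benzyloxy)benzaldehyde | O=Cc1ccc(OCc2ccccc2)c(OCc2ccccc2)c1 | starting material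
17 | (E)-aryloxocarbenium ion from 15 and 16 (cation of the ion pair with the catalyst anion) | O=C(O/C=C\c1c(/[O+]=C/c2ccc(OCc3ccccc3)c(OCc3ccccc3)c2)cc(OCc2ccccc2)cc1OCc1ccccc1)c1cc(OCc2ccccc2)c(OCc2ccccc2)c(OCc2ccccc2)c1 | intermediate
18 | cis-fused 2-aryl-1,3-dioxolan-2-ylium ion on C3–C4 of the new (2R,3S)-flavan (cation of the ion pair) | c1c(OCc4ccccc4)cc(OCc4ccccc4)c2c1O[C@H](c1ccc(OCc4ccccc4)c(OCc4ccccc4)c1)[C@@H]1OC(c3cc(OCc4ccccc4)c(OCc4ccccc4)c(OCc4ccccc4)c3)=[O+][C@@H]12 | intermediate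
19 | 5,7,3',4'-tetra-O-benzyl-3-O-(3,4,5-tri-O-benzylgalloyl)epicatechin-(4β→6)-8-bromo-3,5,7,3',4'-penta-O-benzylcatechin | c1c(OCc4ccccc4)cc(OCc4ccccc4)c2c1O[C@H](c1ccc(OCc4ccccc4)c(OCc4ccccc4)c1)[C@H](OC(=O)c1cc(OCc4ccccc4)c(OCc4ccccc4)c(OCc4ccccc4)c1)[C@H]2c1c(OCc4ccccc4)c(Br)c2c(c1OCc4ccccc4)C[C@H](OCc4ccccc4)[C@@H](c1ccc(OCc4ccccc4)c(OCc4ccccc4)c1)O2 | intermediate
20 | (−)-epicatechin | O[C@@H]1Cc2c(O)cc(O)cc2O[C@@H]1c1ccc(O)c(O)c1 | starting material
21 | 5,7,3',4'-tetra-O-benzyl-(−)-epicatechin | O[C@@H]1Cc2c(OCc3ccccc3)cc(OCc3ccccc3)cc2O[C@@H]1c1ccc(OCc2ccccc2)c(OCc2ccccc2)c1 | intermediate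
22 | 2-ethoxyethanol | CCOCCO | starting material
23 | 5,7,3',4'-tetra-O-benzyl-4β-(2-ethoxyethoxy)epicatechin | O[C@@H]1[C@@H](OCCOCC)c2c(OCc3ccccc3)cc(OCc3ccccc3)cc2O[C@@H]1c1ccc(OCc2ccccc2)c(OCc2ccccc2)c1 | intermediate
24 | 8-bromo-5,7,3',4'-tetra-O-benzyl-4β-(2-ethoxyethoxy)epicatechin | O[C@@H]1[C@@H](OCCOCC)c2c(OCc3ccccc3)cc(OCc3ccccc3)c(Br)c2O[C@@H]1c1ccc(OCc2ccccc2)c(OCc2ccccc2)c1 | intermediate
25 | 8-bromo-5,7,3',4'-tetra-O-benzyl-4β-(2-ethoxyethoxy)epicatechin 3-O-(3,4,5-tri-O-benzylgallate) | O=C(O[C@@H]1[C@@H](OCCOCC)c2c(OCc3ccccc3)cc(OCc3ccccc3)c(Br)c2O[C@@H]1c1ccc(OCc2ccccc2)c(OCc2ccccc2)c1)c1cc(OCc2ccccc2)c(OCc2ccccc2)c(OCc2ccccc2)c1 | intermediate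
26 | protected trimer: [8-bromo-tetra-O-benzyl-3-O-(tri-O-benzylgalloyl)epicatechin]-(4β→8)-[tetra-O-benzyl-3-O-(tri-O-benzylgalloyl)epicatechin]-(4β→6)-[8-bromo-penta-O-benzylcatechin] | O=C(O[C@@H]1[C@@H](c2c(OCc4ccccc4)cc(OCc4ccccc4)c3c2O[C@H](c2ccc(OCc4ccccc4)c(OCc4ccccc4)c2)[C@H](OC(=O)c2cc(OCc4ccccc4)c(OCc4ccccc4)c(OCc4ccccc4)c2)[C@H]3c2c(OCc4ccccc4)c(Br)c3c(c2OCc4ccccc4)C[C@H](OCc4ccccc4)[C@@H](c2ccc(OCc4ccccc4)c(OCc4ccccc4)c2)O3)c2c(OCc4ccccc4)cc(OCc4ccccc4)c(Br)c2O[C@@H]1c1ccc(OCc4ccccc4)c(OCc4ccccc4)c1)c1cc(OCc4ccccc4)c(OCc4ccccc4)c(OCc4ccccc4)c1 | intermediate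
27 | epicatechin 3-O-gallate-(4β→8)-epicatechin 3-O-gallate-(4β→6)-catechin | O=C(O[C@@H]1[C@@H](c2c(O)cc(O)c3c2O[C@H](c2ccc(O)c(O)c2)[C@H](OC(=O)c2cc(O)c(O)c(O)c2)[C@H]3c2c(O)cc3c(c2O)C[C@H](O)[C@@H](c2ccc(O)c(O)c2)O3)c2c(O)cc(O)cc2O[C@@H]1c1ccc(O)c(O)c1)c1cc(O)c(O)c(O)c1 | target

**Step count and risks**

Total steps: 15. Longest linear sequence: 8 steps (steps 4, 5, 6, 7, 8, 9, 14, 15).

Step 9 (key step). What may go wrong:
- weak enantiofacial discrimination at the aryloxocarbenium ion;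
- protonation of the enol ester at C3, with loss of the Z geometry or of the galloyl group;
- acyl transfer to the free phenol followed by closure to a benzofuran;
- direct hydroxyalkylation of arene 6 by the aldehyde.

The fallback uses known chemistry and takes the middle unit from the chiral pool. It sets out from compound 23: Steglich esterification with acid 13 (DCC, DMAP, CH2Cl2) should give 5,7,3',4'-tetra-O-benzyl-4β-(2-ethoxyethoxy)epicatechin 3-O-(3,4,5-tri-O-benzylgallate) F1. Friedel–Crafts union of F1 with an excess of the C8-blocked arene 6 (Me3SiOSO2CF3, CH2Cl2, −78 °C) should then form the 4β→6 bond, and the route is rejoined at compound 19.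

Step 14. What may go wrong:
- slow ionisation and steric congestion between two galloylated partners;
- partial attack at C6 instead of C8 of the middle unit;
- acid-induced cleavage of the 4→6 bond already present.

The fallback reverses the order of the two interflavan bonds by orthogonal activation. It sets out from compound 23: exchange with 2,6-dimethylbenzenethiol (BF3·OEt2, CH2Cl2, −78 °C) should give 5,7,3',4'-tetra-O-benzyl-4β-[(2,6-dimethylphenyl)thio]epicatechin F2. Steglich esterification with 13 gives its 3-O-(3,4,5-tri-O-benzylgallate) F3. Union of electrophile 25 with F3 (Me3SiOSO2CF3 cat., −78 °C) should occur at C8 of this monomeric unit and leave the thioether untouched, giving the upper–middle dimer 4β-thioether F4. Thiophilic activation of F4 (N-iodosuccinimide, CH2Cl2, −78 °C) in the presence of arene 6 then forms the 4β→6 bond, and the route is rejoined at compound 26.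

Step 7. What may go wrong:
- erosion of Z selectivity;
- competing Markovnikov addition on the hindered, electron-rich alkyne;
- migration or loss of the silyl group at 60 °C in the presence of the acid.

The fallback makes the C–O bond on a preformed Z alkene. It sets out from compound 10: Stork–Zhao olefination ((iodomethyl)triphenylphosphonium iodide, NaN(SiMe3)2, THF, −78 °C) should give (Z)-[3,5-bis(benzyloxy)-2-(2-iodoethenyl)phenoxy](tert-butyl)dimethylsilane F5. Ullmann-type coupling of F5 with acid 13 (CuI, a phenanthroline ligand, Cs2CO3, toluene, 80 °C), with retention of the alkene geometry, returns to the route at compound 14.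

**Further compounds**

F1 | step 9 | 5,7,3',4'-tetra-O-benzyl-4β-(2-ethoxyethoxy)epicatechin 3-O-(3,4,5-tri-O-benzylgallate) | O=C(O[C@@H]1[C@@H](OCCOCC)c2c(OCc3ccccc3)cc(OCc3ccccc3)cc2O[C@@H]1c1ccc(OCc2ccccc2)c(OCc2ccccc2)c1)c1cc(OCc2ccccc2)c(OCc2ccccc2)c(OCc2ccccc2)c1
F2 | step 14 | 5,7,3',4'-tetra-O-benzyl-4β-[(2,6-dimethylphenyl)thio]epicatechin | O[C@@H]1[C@@H](Sc3c(C)cccc3C)c2c(OCc3ccccc3)cc(OCc3ccccc3)cc2O[C@@H]1c1ccc(OCc2ccccc2)c(OCc2ccccc2)c1
F3 | step 14 | 5,7,3',4'-tetra-O-benzyl-4β-[(2,6-dimethylphenyl)thio]epicatechin 3-O-(3,4,5-tri-O-benzylgallate) | O=C(O[C@@H]1[C@@H](Sc3c(C)cccc3C)c2c(OCc3ccccc3)cc(OCc3ccccc3)cc2O[C@@H]1c1ccc(OCc2ccccc2)c(OCc2ccccc2)c1)c1cc(OCc2ccccc2)c(OCc2ccccc2)c(OCc2ccccc2)c1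
F4 | step 14 | [8-bromo-tetra-O-benzyl-3-O-(tri-O-benzylgalloyl)epicatechin]-(4β→8)-[tetra-O-benzyl-4β-[(2,6-dimethylphenyl)thio]-3-O-(tri-O-benzylgalloyl)epicatechin] | O=C(O[C@@H]1[C@@H](c2c(OCc4ccccc4)cc(OCc4ccccc4)c3c2O[C@H](c2ccc(OCc4ccccc4)c(OCc4ccccc4)c2)[C@H](OC(=O)c2cc(OCc4ccccc4)c(OCc4ccccc4)c(OCc4ccccc4)c2)[C@H]3Sc2c(C)cccc2C)c2c(OCc4ccccc4)cc(OCc4ccccc4)c(Br)c2O[C@@H]1c1ccc(OCc4ccccc4)c(OCc4ccccc4)c1)c1cc(OCc4ccccc4)c(OCc4ccccc4)c(OCc4ccccc4)c1
F5 | step 7 | (Z)-[3,5-bis(benzyloxy)-2-(2-iodoethenyl)phenoxy](tert-butyl)dimethylsilane | I/C=C\c1c(O[Si](C)(C)C(C)(C)C)cc(OCc2ccccc2)cc1OCc1ccccc1
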